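40.6% is the number to start from: in the midnight run, the target rate between the last two readings is that fraction of the rate up to the first reading, yet starting material still stands at 83.0%.

| flask | starting material | partner | free catalyst | temperature | remark | time |
|---|---|---|---|---|---|---|
| noon | 0.12 M | 0.072 M | 60 µM | 82 °C | run made earlier |  |
| midnight | 0.12 M | 0.16 M | 60 µM | 110 °C | run made earlier |  |
| spring | 0.18 M | 0.108 M | 60 µM | 82 °C | run made earlier |  |
| zeta | 0.12 M | 0.108 M | 60 µM | 70 °C |  | 4.0 h |
| eta | 0.12 M | 0.108 M | 60 µM | 120 °C |  | 4.0 h |
| epsilon | 0.12 M | 0.108 M | 60 µM | 95 °C |  | 4.0 h |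

| run | time / min | target / % | starting material / % |
|---|---|---|---|
| noon | 30.0 | 4.2 | 96.2 |
| noon | 50.0 | 6.6 | 93.4 |
| noon | 80.0 | 9.8 | 90.2 |
| noon | 90.0 | 11.2 | 89.5 |
| noon | 120 | 14.1 | 85.7 |
| midnight | 3.00 | 3.3 | 97.3 |
| midnight | 6.00 | 5.6 | 94.7 |
| midnight | 8.00 | 6.5 | 93.5 |
| midnight | 15.0 | 10.1 | 89.2 |
| midnight | 30.0 | 16.8 | 83.0 |
| spring | 12.0 | 1.4 | 98.9 |
| spring | 20.0 | 1.8 | 98.3 |
| spring | 30.0 | 2.5 | 96.8 |
| spring | 60.0 | 5.7 | 94.2 |
| spring | 120 | 10.6 | 90.3 |

(standard deviation of a reading: 0.3 percentage points)

* the flask that comes out highest in amount of target, in percent of the starting material charged, or "all alike" when all lie within 1.5 percentage points (zeta / eta / epsilon / all alike)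
* target at the end, in percent of the starting material charged, zeta
* target at the end, in percent of the starting material charged, eta
* target at the end, in percent of the starting material charged, epsilon



The new flasks charge partner at 0.108 M against 0.12 M of starting material, which makes partner the limiting reagent, so I write its balance. Partner leaves through the catalyst, I assume one per target, or by a loss of its own, and I want the ratio of those two rates. No reading shows partner, so I assume that the midnight rate follows it. That puts about 0.0950 M of partner gone around the middle of the last interval, with about 0.0161 M of target made. By this estimate the loss took 4.89 times what the catalytic use took. If the loss goes with partner squared and the use with partner, the ratio scales with the charge, giving 3.30 for eta, taken at the midnight temperature although eta is hotter. The share reaching target is then 23.3%, and the target budget, the partner charge times that share, is 0.0251 M. For eta, my own figure is 20.9%.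

The forecast picks epsilon, with zeta 11.5% (9.5% to 14%), eta 30% (18% to 45%) and epsilon 35% (28% to 42%). It holds that at the hottest setting “the catalyst dies early”. Its eta stands above mine.

The flasks give zeta 13.3%, eta 22.9% and epsilon 28.9%, so epsilon is highest.

    partner + free catalyst → catalyst intermediate A (k = 6700 L mol⁻¹ h⁻¹, Ea = 36.0 kJ mol⁻¹)
    catalyst intermediate A → catalyst intermediate B (k = 540 h⁻¹, Ea = 94.0 kJ mol⁻¹)
    starting material + catalyst intermediate B → catalyst intermediate C (k = 20000 L mol⁻¹ h⁻¹, Ea = 49.0 kJ mol⁻¹)
    catalyst intermediate C → free catalyst + target (k = 100 h⁻¹, Ea = 83.0 kJ mol⁻¹)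
    2 partner → homo dimer (k = 1.80 L mol⁻¹ h⁻¹, Ea = 78.0 kJ mol⁻¹)
    (constants at 70 °C)

At the end of eta, free catalyst stands at >99.9% and starting material at 77.1%, but partner is down to 0.00531%. Taking away the path to homo dimer, one part of the story, lifts eta from 22.9% to 89.9%, and in eta more time changes nothing. Zeta differs: there the time given is the largest single effect on the shortfall, though not its main reason, and ten times as long lifts target from 13.3% to 34.1%. The neighbour with 0.048 M of starting material keeps eta's partner, so the budget of 0.0251 M gives 52.3% there. The computed flask gives 54.9%.

The data are calculated on assumed constants, and the scatter is random.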